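## The problem

Target 25 is (2E,6E,10E,14R)-16-(2,5-dihydroxy-3-methylphenyl)-14-hydroxy-2,6,10,14-tetramethylhexadeca-2,6,10-trienoic acid. It is an open-chain meroterpenoid, so no ring has to be closed: a 2-alkyl-6-methylhydroquinone must be joined to an unbranched chain, numbered here from the benzylic CH2 (C1) to the carboxyl carbon (C16), with ring atoms C1' (chain-bearing) to C6'. The three trisubstituted alkenes C6=C7, C10=C11 and C14=C15 are all E and spaced as in farnesol, so their geometry is better bought than made. The only stereocentre, C3 (R), is a tertiary carbinol with CH3, OH and two CH2CH2 arms that first differ three bonds out (the arene beyond C1, the C6=C7 alkene beyond C5). Nothing else in the molecule can relay stereochemistry to it, and a reagent attacking a C3 ketone or alkene can scarcely tell the arms apart. The free hydroquinone is oxidised by air to the quinone, fastest as its phenoxide, and under acid the C3 hydroxyl ionises and is trapped by the C6' oxygen as a chromanol, which also erases C3. The 1,5-polyene likewise forbids strong acid, and the enoic acid is an electrophile towards organometallics, so the phenols stay masked to the end and C16 travels as a protected alcohol. The enabling feature is that C3 bears a methyl group and C4 is a plain methylene. Without the C4 arm, C3 is a secondary methyl carbinol (CH3 against CH2CH2Ar, an easy distinction), its C3–H is α to oxygen and removable, C4 is a primary carbon that can carry boron, and the ring is insulated from C3 by C1 and C2.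

## Retrosynthesis

**End game, Si–O, C16 and C–B adjustments.** Target 25 is taken back to its bis(triisopropylsilyl) ether 24, so that the last step cuts only two Si–O bonds and the hydroquinone is exposed once, under buffered non-oxidising conditions. Acid 24 comes from enal 23 and allylic alcohol 22, and 22 from the C16 tert-butyldimethylsilyl ether 21. C16 is kept at the alcohol level because an enoate would not survive the organolithium of the key step, and the alkyl silyl ether can be removed by mild acid while the aryl silyl ethers stay. Carbinol 21 comes from the tertiary boronic ester 20 by oxidation of C–B to C–O, which retains configuration.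

**C3–C4, the key cut.** Boronic ester 20 is divided into the hindered benzoate 8 of a secondary methyl carbinol (C1–C3 plus the ring) and the primary boronic ester 17 (C4–C16). Against a cut at C1–C2 or C5–C6 this is the only one that makes the stereocentre while joining the halves, and it turns the hard CH2CH2/CH2CH2 distinction into the trivial CH3/CH2 distinction of 8. Both fragments are far simpler, each holding about half of the carbons and 8 holding one easily sourced stereocentre. The forward reaction must deprotonate C3–H of 8 without touching the ring, hold the configuration of the tertiary organolithium, and move C4 from boron to C3 stereospecifically.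

**C1'–C1, arene to side chain.** Benzoate 8 is cut between the ring and C1 into aryl bromide 4 and the butenyl benzoate 6, itself the ester of (S)-but-3-en-2-ol 5. Against alkynylation of 4 followed by hydrogenation and esterification this saves a step, avoids a reduction, and puts the bulky ester on a small alcohol before the coupling. Demanded is a hydroboration that places boron on the terminal carbon and an sp3–sp2 cross-coupling that tolerates an ortho silyloxy group.

**Ring substituents.** Bromide 4 is traced through hydroquinone 3 and bromophenol 2 to 4-methoxy-2-methylphenol 1, in which the free hydroxyl leaves only one open ortho position for bromine, so the 1,2,3,5 pattern of the target follows from directing effects alone. The methyl ether is exchanged for silyl because a methoxy group with two free ortho positions would invite ring lithiation in the key step and could later be removed only through the quinone.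

**C4–C5 and the chain terminus.** Boronic ester 17 is the six-membered analogue of pinacol ester 15, needed because the crowded ate complex of the key step forms cleanly only with a small diol on boron. Ester 15 is cut between C4 and C5 into allylic bromide 13 and bis(pinacolatoboryl)methane 14, which supplies C4 together with its boron in one operation. Bromide 13 comes from alcohol 12, acetate 11 and hydroxy acetate 10, and 10 from (2E,6E)-farnesyl acetate 9 by oxidation of the terminal E-methyl group. All three alkene geometries are thus inherited, and only the SN2 course of the alkylation and the site of the allylic oxidation have to be secured.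

## Roads not taken

**Alternative 1:** The cut runs through the benzene ring. Its six carbons are traced to the terminal alkyne A2 (the whole chain ending in a but-3-ynyl group at C1, C3 already set and silylated, C16 as methyl ester), the chromium propenyl(methoxy)carbene complex A3 and one carbonyl ligand. In the forward Dötz benzannulation the alkyne inserts into the Cr=C bond, CO follows, and electrocyclisation gives the 4-methoxyphenol A1. The chain lands next to the new phenol and the propenyl methyl on its other side, exactly the pattern required.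
- Merits: arene regiochemistry is built in, no aryl halide or phenol protection is needed during chain assembly, and the ester can be carried because no organolithium follows.
- Weak points: A2 still contains C3 with its two similar arms, so the real problem is only moved and a second key step is needed. Stoichiometric chromium is applied to the most advanced intermediate. The remaining methyl ether comes off only by oxidation to the quinone and reduction.
- Comparison: for the arene this road is at least as good as the chosen one, which spends three steps on 4 and carries two silyl ethers to the end. The chosen plan sets against that a key step that creates the only stereocentre.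

**Alternative 2:** The cut is C1–C2. The symmetric arene A5 has two equivalent methyl groups; metalation of one with an alkyllithium/potassium alkoxide superbase gives a benzylic anion that opens the 2-methyl-2-alkyloxirane A6 at its CH2 to give carbinol A4.
- Merits: symmetry removes the regiochemical question that costs three steps for 4, the coupling does not touch the stereocentre, and the hydroxyl is already in place.
- Weak points: A6 poses the same CH3/CH2 problem as an epoxidation of a 1,1-disubstituted alkene beside three more electron-rich trisubstituted alkenes, for which no chemoselective asymmetric method exists. A6 would therefore need a chiral four-carbon building block and further C–C couplings. Ring metalation next to the methoxy groups and base-induced opening of the epoxide to an allylic alcohol compete, and the methyl ethers again leave only through the quinone.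
- Comparison: the arene half is shorter, and a final quinone reduction is arguably gentler than fluoride; in both respects this road is better. The chosen plan sets against it an enantiopure catalogue carbinol and a stereospecific bond formation at C3 itself.

**Alternative 3:** The cut is C5–C6. The head is the redox-active ester A8, derived from (R)-linalool A10 (vinyl group turned into the arylethyl arm, prenyl alkene cleaved to the acid); the tail is the (E)-alkenyl iodide A9 carrying the methyl ester. A nickel-catalysed electroreductive decarboxylative alkenylation at a sacrificial anode would give A7.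
- Merits: the stereocentre is taken from the chiral pool, the route is the most convergent, and C16 travels as the ester, so the end needs no oxidation.
- Weak points: the optical purity of A7 cannot exceed that of A10, an essential-oil alcohol that is not always enantiopure. The C6=C7 geometry must be constructed in A9 instead of being bought with farnesol. The primary radical can add to the enoate of A9 or A7 or be reduced, and the methyl ethers need the quinone detour.
- Comparison: in redox economy this road is clearly better, since the chosen plan spends three steps on C16. The chosen plan sets against it a closed-shell key step on a precedented substrate class and a stereocentre whose purity is fixed by a defined reagent.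

Key step: step 12

Assumption: C3 of the target is R as read from its stereo-SMILES, which requires the S benzoate 8; (2E,6E)-farnesyl acetate and (S)-but-3-en-2-ol are treated as catalogue compounds. TIPS = triisopropylsilyl, TBS = tert-butyldimethylsilyl.

## Steps

Step 1
Reactants: 1 4-methoxy-2-methylphenol
Product: 2 2-bromo-4-methoxy-6-methylphenol
Conditions: Br2 (1.0 equiv), CH2Cl2, −10 → 0 °C
Reagents that add atoms: bromine, BrBr
Why: Electrophilic aromatic bromination; the hydroxyl is the strongest director, its para position is blocked by OMe and one ortho position by CH3, so bromine should enter at the remaining ortho carbon.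

Step 2
Reactants: 2 2-bromo-4-methoxy-6-methylphenol
Product: 3 2-bromo-6-methylbenzene-1,4-diol
Conditions: BBr3, CH2Cl2, −78 °C → rt; H2O
Reagents that add atoms: none
Why: Lewis-acid cleavage of the aryl methyl ether (bromide attacks the O-methyl group of the boron-bound ether); aryl bromide and ring methyl are inert, and the product is handled under argon.

Step 3
Reactants: 3 2-bromo-6-methylbenzene-1,4-diol
Product: 4 1-bromo-3-methyl-2,5-bis[(triisopropylsilyl)oxy]benzene
Conditions: TIPSOTf (2.4 equiv), 2,6-lutidine, CH2Cl2, 0 °C → rt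
Reagents that add atoms: triisopropylsilyl trifluoromethanesulfonate, CC(C)[Si](OS(=O)(=O)C(F)(F)F)(C(C)C)C(C)C
Why: O-silylation; the silyl triflate is needed for the hydroxyl flanked by Br and CH3, and TIPS is chosen because it should survive aqueous base, alkyllithium and mild acid and is a poor director of ring metalation.

Step 4
Reactants: 5 (S)-but-3-en-2-ol
Product: 6 (S)-but-3-en-2-yl 2,4,6-triisopropylbenzoate
Conditions: NaH, THF, 0 °C; 2,4,6-triisopropylbenzoyl chloride, 0 → 60 °C
Reagents that add atoms: 2,4,6-triisopropylbenzoyl chloride, CC(C)c1cc(C(C)C)c(C(Cl)=O)c(C(C)C)c1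
Why: O-acylation of the sodium alkoxide; the carbinol C–O bond is not touched, so the S configuration is retained, and the doubly ortho-branched benzoate is the directing and leaving group needed in step 12.

Step 5
Reactants: 6 (S)-but-3-en-2-yl 2,4,6-triisopropylbenzoate; 4 1-bromo-3-methyl-2,5-bis[(triisopropylsilyl)oxy]benzene
Product: 8 (S)-4-{3-methyl-2,5-bis[(triisopropylsilyl)oxy]phenyl}butan-2-yl 2,4,6-triisopropylbenzoate, via B-alkyl-9-BBN adduct 7 (not isolated)
Conditions: 9-BBN, THF, 0 °C → rt; then 4, Pd(OAc)2, SPhos, aq K3PO4, THF, 60 °C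
Reagents that add atoms: 9-borabicyclo[3.3.1]nonane (9-BBN), B1C2CCCC1CCC2 (its boron is carried by 7 only; 8 keeps its hydrogen)
Why: Anti-Markovnikov hydroboration of the vinyl group followed by B-alkyl Suzuki–Miyaura coupling with the electron-rich aryl bromide forms the C1'–C1 bond; the carbinol stereocentre is not involved and the hindered benzoate resists borane and aqueous base.

Step 6
Reactants: 9 (2E,6E)-farnesyl acetate
Product: 10 (2E,6E,10E)-12-hydroxy-3,7,11-trimethyldodeca-2,6,10-trien-1-yl acetate
Conditions: SeO2 (cat.), tBuOOH, salicylic acid (cat.), CH2Cl2, 0 °C → rt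
Reagents that add atoms: tert-butyl hydroperoxide, CC(C)(C)OO (oxygen relayed by SeO2)
Why: Catalytic selenium dioxide allylic oxidation (ene reaction, then [2,3]-sigmatropic shift) should favour the E-methyl group of the terminal, most accessible trisubstituted alkene, the C2=C3 alkene being deactivated by the allylic acetate; any enal from over-oxidation can be returned to 10 by a borohydride treatment.

Step 7
Reactants: 10 (2E,6E,10E)-12-hydroxy-3,7,11-trimethyldodeca-2,6,10-trien-1-yl acetate
Product: 11 (2E,6E,10E)-12-[(tert-butyldimethylsilyl)oxy]-3,7,11-trimethyldodeca-2,6,10-trien-1-yl acetate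
Conditions: TBSCl, imidazole, CH2Cl2, 0 °C → rt
Reagents that add atoms: tert-butyldimethylsilyl chloride, CC(C)(C)[Si](C)(C)Cl
Why: Standard silylation of a primary allylic alcohol; the silyl ether will carry the future C16 through base, alkoxide and organolithium.

Step 8
Reactants: 11 (2E,6E,10E)-12-[(tert-butyldimethylsilyl)oxy]-3,7,11-trimethyldodeca-2,6,10-trien-1-yl acetate
Product: 12 (2E,6E,10E)-12-[(tert-butyldimethylsilyl)oxy]-3,7,11-trimethyldodeca-2,6,10-trien-1-ol
Conditions: K2CO3, MeOH, 0 °C → rt
Reagents that add atoms: none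
Why: Base-catalysed transesterification removes the acetate while the alkyl silyl ether is stable, which differentiates the two allylic termini.

Step 9
Reactants: 12 (2E,6E,10E)-12-[(tert-butyldimethylsilyl)oxy]-3,7,11-trimethyldodeca-2,6,10-trien-1-ol
Product: 13 {[(2E,6E,10E)-12-bromo-2,6,10-trimethyldodeca-2,6,10-trien-1-yl]oxy}(tert-butyl)dimethylsilane
Conditions: CBr4, PPh3, CH2Cl2, −20 → 0 °C; pentane trituration, used at once
Reagents that add atoms: tetrabromomethane, BrC(Br)(Br)Br
Why: Appel reaction; SN2 displacement of the oxyphosphonium at the primary allylic carbon under neutral conditions should keep the E geometry and the silyl ether.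

Step 10
Reactants: 13 {[(2E,6E,10E)-12-bromo-2,6,10-trimethyldodeca-2,6,10-trien-1-yl]oxy}(tert-butyl)dimethylsilane; 14 bis(pinacolatoboryl)methane
Product: 15 tert-butyldimethyl{[(2E,6E,10E)-2,6,10-trimethyl-13-(4,4,5,5-tetramethyl-1,3,2-dioxaborolan-2-yl)trideca-2,6,10-trien-1-yl]oxy}silane
Conditions: 14 (1.5 equiv), NaOtBu, THF, 0 °C (premixed); then 13, 0 °C → rt
Reagents that add atoms: none
Why: Alkoxide-promoted deborylative alkylation: tert-butoxide adds to one boron of 14, loss of the tert-butoxyborane leaves an α-boryl carbanion, and this soft nucleophile should displace the primary allylic bromide by SN2, adding C4 together with its boron.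

Step 11
Reactants: 15 tert-butyldimethyl{[(2E,6E,10E)-2,6,10-trimethyl-13-(4,4,5,5-tetramethyl-1,3,2-dioxaborolan-2-yl)trideca-2,6,10-trien-1-yl]oxy}silane
Product: 17 tert-butyl{[(2E,6E,10E)-13-(5,5-dimethyl-1,3,2-dioxaborinan-2-yl)-2,6,10-trimethyltrideca-2,6,10-trien-1-yl]oxy}dimethylsilane, via boronic acid 16 (not isolated)
Conditions: NaIO4, NH4OAc, acetone/H2O, rt; Et2O extract (not concentrated) + neopentyl glycol, MgSO4, rt
Reagents that add atoms: 2,2-dimethylpropane-1,3-diol (neopentyl glycol), OCC(C)(C)CO; water, O (supplies the hydroxyls of 16 only)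
Why: Periodate cleaves the released pinacol irreversibly (glycol cleavage) and so drives hydrolysis to the boronic acid, while the 1,3-diol is inert to periodate and condenses with the acid over a drying agent to the less hindered six-membered ester.

Step 12
Reactants: 8 (S)-4-{3-methyl-2,5-bis[(triisopropylsilyl)oxy]phenyl}butan-2-yl 2,4,6-triisopropylbenzoate; 17 tert-butyl{[(2E,6E,10E)-13-(5,5-dimethyl-1,3,2-dioxaborinan-2-yl)-2,6,10-trimethyltrideca-2,6,10-trien-1-yl]oxy}dimethylsilane
Product: 20 2-[(3S,6E,10E,14E)-16-[(tert-butyldimethylsilyl)oxy]-3,7,11,15-tetramethyl-1-{3-methyl-2,5-bis[(triisopropylsilyl)oxy]phenyl}hexadeca-6,10,14-trien-3-yl]-5,5-dimethyl-1,3,2-dioxaborinane, via lithiated benzoate 18 (not isolated), via lithium boronate complex 19 (not isolated)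
Conditions: 8 (1.4 equiv), sBuLi (1.3 equiv), TMEDA (6 equiv), CPME, −60 °C; then 17 (1.0 equiv), −60 °C → rt
Reagents that add atoms: sec-butyllithium, CCC(C)[Li] (its lithium sits in 18 and 19 only)
Why: The benzoate carbonyl binds sBuLi/TMEDA and directs removal of the C3–H, giving the chelated tertiary α-oxy organolithium 18 with retention; at −60 °C in this ether it should be configurationally stable. Compound 18 attacks the empty orbital on boron of 17 from the lithium-bearing face (retention) to give ate complex 19, and on warming C4 shifts from boron to C3 antiperiplanar to the departing benzoate (inversion). The closest known reaction type is the lithiation–borylation of secondary dialkyl 2,4,6-triisopropylbenzoates with primary alkyl neopentyl glycol boronic esters, the 4-phenylbutan-2-yl ester being the parent of 8. No ring is closed; one C–C and one C–B bond form. The new stereocentre C3 is controlled solely by the configuration of 8, because each of the three events is stereospecific (S in 20, where boron ranks lowest, becoming R once oxygen replaces boron). The step needs site-selective deprotonation, secured by carbonyl-directed proximity, by the two ortho isopropyl groups that shield the carbonyl from addition, and by TIPS ethers that do not direct ring metalation. It also needs migration of carbon and not oxygen, secured by the primary migrating group and the good benzoate leaving group. The small diol on boron lets the crowded ate complex form irreversibly, which protects the stereochemical outcome.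

Step 13
Reactants: 20 2-[(3S,6E,10E,14E)-16-[(tert-butyldimethylsilyl)oxy]-3,7,11,15-tetramethyl-1-{3-methyl-2,5-bis[(triisopropylsilyl)oxy]phenyl}hexadeca-6,10,14-trien-3-yl]-5,5-dimethyl-1,3,2-dioxaborinane
Product: 21 (3R,6E,10E,14E)-16-[(tert-butyldimethylsilyl)oxy]-3,7,11,15-tetramethyl-1-{3-methyl-2,5-bis[(triisopropylsilyl)oxy]phenyl}hexadeca-6,10,14-trien-3-ol
Conditions: NaBO3·4H2O, THF/H2O, rt
Reagents that add atoms: sodium perborate (used as tetrahydrate), [Na+].[Na+].O[B-]1(O)OO[B-](O)(O)OO1
Why: Oxidation of the C–B bond by 1,2-shift of C3 from boron to peroxide oxygen proceeds with retention, and the mildly basic perborate should spare the aryl silyl ethers and the alkenes.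

Step 14
Reactants: 21 (3R,6E,10E,14E)-16-[(tert-butyldimethylsilyl)oxy]-3,7,11,15-tetramethyl-1-{3-methyl-2,5-bis[(triisopropylsilyl)oxy]phenyl}hexadeca-6,10,14-trien-3-ol
Product: 22 (2E,6E,10E,14R)-2,6,10,14-tetramethyl-16-{3-methyl-2,5-bis[(triisopropylsilyl)oxy]phenyl}hexadeca-2,6,10-triene-1,14-diol
Conditions: PPTS, MeOH, rt → 40 °C
Reagents that add atoms: none
Why: Mild acid methanolysis removes the unhindered primary alkyl silyl ether; the aryl TIPS ethers are far slower, and with both phenols masked the tertiary alcohol cannot close to a chromanol.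

Step 15
Reactants: 22 (2E,6E,10E,14R)-2,6,10,14-tetramethyl-16-{3-methyl-2,5-bis[(triisopropylsilyl)oxy]phenyl}hexadeca-2,6,10-triene-1,14-diol
Product: 23 (2E,6E,10E,14R)-14-hydroxy-2,6,10,14-tetramethyl-16-{3-methyl-2,5-bis[(triisopropylsilyl)oxy]phenyl}hexadeca-2,6,10-trienal
Conditions: MnO2, CH2Cl2, rt
Reagents that add atoms: none
Why: Manganese dioxide oxidises only the allylic primary alcohol, keeps the E geometry, and cannot oxidise the tertiary carbinol.

Step 16
Reactants: 23 (2E,6E,10E,14R)-14-hydroxy-2,6,10,14-tetramethyl-16-{3-methyl-2,5-bis[(triisopropylsilyl)oxy]phenyl}hexadeca-2,6,10-trienal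
Product: 24 (2E,6E,10E,14R)-14-hydroxy-2,6,10,14-tetramethyl-16-{3-methyl-2,5-bis[(triisopropylsilyl)oxy]phenyl}hexadeca-2,6,10-trienoic acid
Conditions: NaClO2, NaH2PO4, 2-methylbut-2-ene (large excess), tBuOH/H2O, 0 °C → rt
Reagents that add atoms: sodium chlorite, [Na+].[O-]Cl=O
Why: Pinnick oxidation of the enal to the enoic acid; the excess scavenger alkene intercepts hypochlorous acid before it can reach the chain alkenes or the silylated arene.

Step 17
Reactants: 24 (2E,6E,10E,14R)-14-hydroxy-2,6,10,14-tetramethyl-16-{3-methyl-2,5-bis[(triisopropylsilyl)oxy]phenyl}hexadeca-2,6,10-trienoic acid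
Product: 25 (2E,6E,10E,14R)-16-(2,5-dihydroxy-3-methylphenyl)-14-hydroxy-2,6,10,14-tetramethylhexadeca-2,6,10-trienoic acid
Conditions: Bu4NF, AcOH, THF (degassed, argon), 0 °C; aq NH4Cl work-up under argon
Reagents that add atoms: none
Why: Fluoride cleaves both aryl Si–O bonds; acetic acid protonates each phenoxide as it forms, which should suppress air oxidation, and is too weak to ionise the C3 carbinol.

## Compound list

1 | 4-methoxy-2-methylphenol | COc1ccc(O)c(C)c1 | starting material
2 | 2-bromo-4-methoxy-6-methylphenol | COc1cc(C)c(O)c(Br)c1 | intermediate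
3 | 2-bromo-6-methylbenzene-1,4-diol | Cc1cc(O)cc(Br)c1O | intermediate
4 | 1-bromo-3-methyl-2,5-bis[(triisopropylsilyl)oxy]benzene | Cc1cc(O[Si](C(C)C)(C(C)C)C(C)C)cc(Br)c1O[Si](C(C)C)(C(C)C)C(C)C | intermediate
5 | (S)-but-3-en-2-ol | C[C@H](O)C=C | starting material
6 | (S)-but-3-en-2-yl 2,4,6-triisopropylbenzoate | C[C@H](OC(=O)c1c(C(C)C)cc(C(C)C)cc1C(C)C)C=C | intermediate
7 | (S)-4-(9-borabicyclo[3.3.1]nonan-9-yl)butan-2-yl 2,4,6-triisopropylbenzoate | C[C@H](OC(=O)c1c(C(C)C)cc(C(C)C)cc1C(C)C)CCB1C2CCCC1CCC2 | intermediate
8 | (S)-4-{3-methyl-2,5-bis[(triisopropylsilyl)oxy]phenyl}butan-2-yl 2,4,6-triisopropylbenzoate | C[C@H](OC(=O)c1c(C(C)C)cc(C(C)C)cc1C(C)C)CCc1cc(O[Si](C(C)C)(C(C)C)C(C)C)cc(C)c1O[Si](C(C)C)(C(C)C)C(C)C | intermediate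
9 | (2E,6E)-farnesyl acetate | CC(C)=CCC/C(C)=C/CC/C(C)=C/COC(C)=O | starting material
10 | (2E,6E,10E)-12-hydroxy-3,7,11-trimethyldodeca-2,6,10-trien-1-yl acetate | C/C(=C\CC/C(C)=C/COC(C)=O)CC/C=C(\C)CO | intermediate
11 | (2E,6E,10E)-12-[(tert-butyldimethylsilyl)oxy]-3,7,11-trimethyldodeca-2,6,10-trien-1-yl acetate | C/C(=C\CC/C(C)=C/COC(C)=O)CC/C=C(\C)CO[Si](C)(C)C(C)(C)C | intermediate
12 | (2E,6E,10E)-12-[(tert-butyldimethylsilyl)oxy]-3,7,11-trimethyldodeca-2,6,10-trien-1-ol | C/C(=C\CC/C(C)=C/CO)CC/C=C(\C)CO[Si](C)(C)C(C)(C)C | intermediate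
13 | {[(2E,6E,10E)-12-bromo-2,6,10-trimethyldodeca-2,6,10-trien-1-yl]oxy}(tert-butyl)dimethylsilane | C/C(=C\CC/C(C)=C/CBr)CC/C=C(\C)CO[Si](C)(C)C(C)(C)C | intermediate
14 | bis(pinacolatoboryl)methane | CC1(C)OB(CB2OC(C)(C)C(C)(C)O2)OC1(C)C | starting material
15 | tert-butyldimethyl{[(2E,6E,10E)-2,6,10-trimethyl-13-(4,4,5,5-tetramethyl-1,3,2-dioxaborolan-2-yl)trideca-2,6,10-trien-1-yl]oxy}silane | C/C(=C\CC/C(C)=C/CCB1OC(C)(C)C(C)(C)O1)CC/C=C(\C)CO[Si](C)(C)C(C)(C)C | intermediate
16 | [(3E,7E,11E)-13-[(tert-butyldimethylsilyl)oxy]-4,8,12-trimethyltrideca-3,7,11-trien-1-yl]boronic acid | C/C(=C\CC/C(C)=C/CCB(O)O)CC/C=C(\C)CO[Si](C)(C)C(C)(C)C | intermediate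
17 | tert-butyl{[(2E,6E,10E)-13-(5,5-dimethyl-1,3,2-dioxaborinan-2-yl)-2,6,10-trimethyltrideca-2,6,10-trien-1-yl]oxy}dimethylsilane | C/C(=C\CC/C(C)=C/CCB1OCC(C)(C)CO1)CC/C=C(\C)CO[Si](C)(C)C(C)(C)C | intermediate
18 | (S)-2-lithio-4-{3-methyl-2,5-bis[(triisopropylsilyl)oxy]phenyl}butan-2-yl 2,4,6-triisopropylbenzoate (lithium in place of the carbinol hydrogen of 8, configuration retained) | C[C@]([Li])(OC(=O)c1c(C(C)C)cc(C(C)C)cc1C(C)C)CCc1cc(O[Si](C(C)C)(C(C)C)C(C)C)cc(C)c1O[Si](C(C)C)(C(C)C)C(C)C | intermediate
19 | lithium boronate complex: tetracoordinate borate in which the boron of 17 is bonded to the carbinol carbon of 18 in place of lithium (retention), that carbon still carrying the benzoate | [Li+].C[C@]([B-]1(CC/C=C(\C)CC/C=C(\C)CC/C=C(\C)CO[Si](C)(C)C(C)(C)C)OCC(C)(C)CO1)(OC(=O)c1c(C(C)C)cc(C(C)C)cc1C(C)C)CCc1cc(O[Si](C(C)C)(C(C)C)C(C)C)cc(C)c1O[Si](C(C)C)(C(C)C)C(C)C | intermediate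
20 | 2-[(3S,6E,10E,14E)-16-[(tert-butyldimethylsilyl)oxy]-3,7,11,15-tetramethyl-1-{3-methyl-2,5-bis[(triisopropylsilyl)oxy]phenyl}hexadeca-6,10,14-trien-3-yl]-5,5-dimethyl-1,3,2-dioxaborinane | C/C(=C\CC/C(C)=C/CC[C@@](C)(B1OCC(C)(C)CO1)CCc1cc(O[Si](C(C)C)(C(C)C)C(C)C)cc(C)c1O[Si](C(C)C)(C(C)C)C(C)C)CC/C=C(\C)CO[Si](C)(C)C(C)(C)C | intermediate
21 | (3R,6E,10E,14E)-16-[(tert-butyldimethylsilyl)oxy]-3,7,11,15-tetramethyl-1-{3-methyl-2,5-bis[(triisopropylsilyl)oxy]phenyl}hexadeca-6,10,14-trien-3-ol | C/C(=C\CC/C(C)=C/CC[C@@](C)(O)CCc1cc(O[Si](C(C)C)(C(C)C)C(C)C)cc(C)c1O[Si](C(C)C)(C(C)C)C(C)C)CC/C=C(\C)CO[Si](C)(C)C(C)(C)C | intermediate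
22 | (2E,6E,10E,14R)-2,6,10,14-tetramethyl-16-{3-methyl-2,5-bis[(triisopropylsilyl)oxy]phenyl}hexadeca-2,6,10-triene-1,14-diol | C/C(=C\CC/C(C)=C/CC[C@@](C)(O)CCc1cc(O[Si](C(C)C)(C(C)C)C(C)C)cc(C)c1O[Si](C(C)C)(C(C)C)C(C)C)CC/C=C(\C)CO | intermediate
23 | (2E,6E,10E,14R)-14-hydroxy-2,6,10,14-tetramethyl-16-{3-methyl-2,5-bis[(triisopropylsilyl)oxy]phenyl}hexadeca-2,6,10-trienal | C/C(=C\CC/C(C)=C/CC[C@@](C)(O)CCc1cc(O[Si](C(C)C)(C(C)C)C(C)C)cc(C)c1O[Si](C(C)C)(C(C)C)C(C)C)CC/C=C(\C)C=O | intermediate
24 | (2E,6E,10E,14R)-14-hydroxy-2,6,10,14-tetramethyl-16-{3-methyl-2,5-bis[(triisopropylsilyl)oxy]phenyl}hexadeca-2,6,10-trienoic acid | C/C(=C\CC/C(C)=C/CC[C@@](C)(O)CCc1cc(O[Si](C(C)C)(C(C)C)C(C)C)cc(C)c1O[Si](C(C)C)(C(C)C)C(C)C)CC/C=C(\C)C(=O)O | intermediate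
25 | (2E,6E,10E,14R)-16-(2,5-dihydroxy-3-methylphenyl)-14-hydroxy-2,6,10,14-tetramethylhexadeca-2,6,10-trienoic acid | C/C(=C\CC/C(C)=C/CC[C@@](C)(O)CCc1cc(O)cc(C)c1O)CC/C=C(\C)C(=O)O | target

## Step count and least certain steps

Total: 17 steps. Longest linear sequence: 12 steps (9 → 25, steps 6 to 17); the arene branch reaches 8 in four linear steps from 1, with one further step for 6.

**Step 12 (key step).** Most likely failure: deprotonation of 8 is slow and incomplete, so unreacted sBuLi adds to the boron of 17 and wastes the more valuable fragment, while slow capture of the hindered organolithium gives time for its decomposition or loss of configuration. Fallback, from 8 to 20: the lithiation of 8 is run alone and quenched with Me3SnCl to give (R)-4-{3-methyl-2,5-bis[(triisopropylsilyl)oxy]phenyl}-2-(trimethylstannyl)butan-2-yl 2,4,6-triisopropylbenzoate F1, which can be purified and its enantiopurity checked. Tin–lithium exchange with nBuLi (1 equiv, −78 °C), which retains configuration, then regenerates 18 free of excess base and diamine, and addition of 17 leads through 19 back to 20.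

**Step 5.** Most likely failure: slow oxidative addition and transmetalation at the hindered, electron-rich bromide, with protodeboronation of the alkylborane and partial loss of an aryl silyl group in hot aqueous base. Fallback, from 4 to 8: Sonogashira coupling of 4 with commercial (R)-but-3-yn-2-ol (Pd(PPh3)2Cl2, CuI, iPr2NH) gives (R)-4-{3-methyl-2,5-bis[(triisopropylsilyl)oxy]phenyl}but-3-yn-2-ol F2. Hydrogenation (H2, Pd/C, EtOAc) gives (R)-4-{3-methyl-2,5-bis[(triisopropylsilyl)oxy]phenyl}butan-2-ol F3. Mitsunobu esterification with 2,4,6-triisopropylbenzoic acid (PPh3, diisopropyl azodicarboxylate, THF) inverts the carbinol and returns to 8.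

**Step 10.** Most likely failure: tert-butoxide attacks the allylic bromide directly (elimination to a diene, ether formation or SN2' attack) before the boryl carbanion does, and the product may protodeboronate. Fallback, from 11 to 15: borylation of the allylic acetate 11 with bis(pinacolato)diboron and Pd2(dba)3 (a complex of zerovalent palladium) gives tert-butyldimethyl{[(2E,6E,10E)-2,6,10-trimethyl-12-(4,4,5,5-tetramethyl-1,3,2-dioxaborolan-2-yl)dodeca-2,6,10-trien-1-yl]oxy}silane F4. Matteson homologation with chloromethyllithium (BrCH2Cl, nBuLi, THF, −78 °C → rt) then inserts C4 and returns to 15.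

**Step 11.** Most likely failure: incomplete removal of pinacol, or hydrolysis of the less robust six-membered ester during purification, with loss of the silyl ether if the medium turns acidic. Fallback, from 15 to 17: transesterification with diethanolamine in Et2O precipitates 2-[(3E,7E,11E)-13-[(tert-butyldimethylsilyl)oxy]-4,8,12-trimethyltrideca-3,7,11-trien-1-yl]-1,3,6,2-dioxazaborocane F5, which is filtered off. Brief shaking with neopentyl glycol in Et2O over a pH 4–5 acetate buffer then returns to 17.

**Step 17.** Most likely failure: air oxidation of the hydroquinone while it passes through its phenoxide, and acid-induced cyclisation to the chromanol during work-up or chromatography. Fallback, from 24 to 25: the oxidation is accepted and completed, desilylation with Bu4NF followed by Ag2O giving (2E,6E,10E,14R)-14-hydroxy-2,6,10,14-tetramethyl-16-(5-methyl-3,6-dioxocyclohexa-1,4-dien-1-yl)hexadeca-2,6,10-trienoic acid F6, a quinone that can be chromatographed. Reduction with aqueous Na2S2O4 in Et2O/H2O under argon returns to 25 under neutral conditions, with extraction as the only isolation.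

## Further compounds

F1 | step 12 | (R)-4-{3-methyl-2,5-bis[(triisopropylsilyl)oxy]phenyl}-2-(trimethylstannyl)butan-2-yl 2,4,6-triisopropylbenzoate | C[C@]([Sn](C)(C)C)(OC(=O)c1c(C(C)C)cc(C(C)C)cc1C(C)C)CCc1cc(O[Si](C(C)C)(C(C)C)C(C)C)cc(C)c1O[Si](C(C)C)(C(C)C)C(C)C
F2 | step 5 | (R)-4-{3-methyl-2,5-bis[(triisopropylsilyl)oxy]phenyl}but-3-yn-2-ol | C[C@@H](O)C#Cc1cc(O[Si](C(C)C)(C(C)C)C(C)C)cc(C)c1O[Si](C(C)C)(C(C)C)C(C)C
F3 | step 5 | (R)-4-{3-methyl-2,5-bis[(triisopropylsilyl)oxy]phenyl}butan-2-ol | C[C@@H](O)CCc1cc(O[Si](C(C)C)(C(C)C)C(C)C)cc(C)c1O[Si](C(C)C)(C(C)C)C(C)C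
F4 | step 10 | tert-butyldimethyl{[(2E,6E,10E)-2,6,10-trimethyl-12-(4,4,5,5-tetramethyl-1,3,2-dioxaborolan-2-yl)dodeca-2,6,10-trien-1-yl]oxy}silane | C/C(=C\CC/C(C)=C/CB1OC(C)(C)C(C)(C)O1)CC/C=C(\C)CO[Si](C)(C)C(C)(C)C
F5 | step 11 | 2-[(3E,7E,11E)-13-[(tert-butyldimethylsilyl)oxy]-4,8,12-trimethyltrideca-3,7,11-trien-1-yl]-1,3,6,2-dioxazaborocane | C/C(=C\CC/C(C)=C/CCB1OCCNCCO1)CC/C=C(\C)CO[Si](C)(C)C(C)(C)C
F6 | step 17 | (2E,6E,10E,14R)-14-hydroxy-2,6,10,14-tetramethyl-16-(5-methyl-3,6-dioxocyclohexa-1,4-dien-1-yl)hexadeca-2,6,10-trienoic acid | C/C(=C\CC/C(C)=C/CC[C@@](C)(O)CCC1=CC(=O)C=C(C)C1=O)CC/C=C(\C)C(=O)O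
A1 | alternative 1 | methyl (2E,6E,10E,14R)-16-(2-hydroxy-5-methoxy-3-methylphenyl)-2,6,10,14-tetramethyl-14-[(triethylsilyl)oxy]hexadeca-2,6,10-trienoate | C/C(=C\CC/C(C)=C/CC[C@@](C)(O[Si](CC)(CC)CC)CCc1cc(OC)cc(C)c1O)CC/C=C(\C)C(=O)OC
A2 | alternative 1 | methyl (2E,6E,10E,14R)-2,6,10,14-tetramethyl-14-[(triethylsilyl)oxy]octadeca-2,6,10-trien-17-ynoate | C/C(=C\CC/C(C)=C/CC[C@@](C)(O[Si](CC)(CC)CC)CCC#C)CC/C=C(\C)C(=O)OC
A3 | alternative 1 | pentacarbonyl[(2E)-1-methoxybut-2-en-1-ylidene]chromium, Cr(CO)5[C(OMe)CH=CHMe] | COC(/C=C/C)=[Cr](=C=O)(=C=O)(=C=O)(=C=O)=C=O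
A4 | alternative 2 | (3R,6E,10E,14E)-16-[(tert-butyldimethylsilyl)oxy]-1-(2,5-dimethoxy-3-methylphenyl)-3,7,11,15-tetramethylhexadeca-6,10,14-trien-3-ol | C/C(=C\CC/C(C)=C/CC[C@@](C)(O)CCc1cc(OC)cc(C)c1OC)CC/C=C(\C)CO[Si](C)(C)C(C)(C)C
A5 | alternative 2 | 2,5-dimethoxy-1,3-dimethylbenzene | COc1cc(C)c(OC)c(C)c1
A6 | alternative 2 | tert-butyldimethyl{[(2E,6E,10E)-2,6,10-trimethyl-13-[(2R)-2-methyloxiran-2-yl]trideca-2,6,10-trien-1-yl]oxy}silane | C/C(=C\CC/C(C)=C/CC[C@@]1(C)OC1)CC/C=C(\C)CO[Si](C)(C)C(C)(C)C
A7 | alternative 3 | methyl (2E,6E,10E,14R)-16-(2,5-dimethoxy-3-methylphenyl)-2,6,10,14-tetramethyl-14-[(triethylsilyl)oxy]hexadeca-2,6,10-trienoate | C/C(=C\CC/C(C)=C/CC[C@@](C)(O[Si](CC)(CC)CC)CCc1cc(OC)cc(C)c1OC)CC/C=C(\C)C(=O)OC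
A8 | alternative 3 | 1,3-dioxoisoindolin-2-yl (4S)-6-(2,5-dimethoxy-3-methylphenyl)-4-methyl-4-[(triethylsilyl)oxy]hexanoate | O=C(CC[C@@](C)(O[Si](CC)(CC)CC)CCc1cc(OC)cc(C)c1OC)ON1C(=O)c2ccccc2C1=O
A9 | alternative 3 | methyl (2E,6E,10E)-11-iodo-2,6,10-trimethylundeca-2,6,10-trienoate | I/C=C(\C)CC/C=C(\C)CC/C=C(\C)C(=O)OC
A10 | alternative 3 | (R)-linalool, (3R)-3,7-dimethylocta-1,6-dien-3-ol | CC(C)=CCC[C@@](C)(O)C=C
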